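**Strategy.** The depside is cut at the aryl ester into ring A acid 19 and a ring B phenol, and ring B is cut back to an open tetraketide: its carboxyl carbon, the oxygenated C2 and C4 and the pentyl-bearing C6 are C1, C3, C5 and C7 of a 3,5,7-trioxododecanoate. In one operation dioxinone 8 is opened to an acylketene, capped as the benzyl ester and folded by a C2-to-C7 aldol into aromatic ring B, leaving the 2-hydroxyl chelated and the 4-hydroxyl free for depside formation. The precursor is a 2,2-dimethyl-1,3-dioxin-4-one carrying a 2,4-dioxononyl chain at C6. Ring A comes from formylation and oxidation of 1-heptyl-3,5-dimethoxybenzene.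

Key step: step 4

Remark on the chemistry: the target has no stereocentre, so no configuration has to be set or kept; aldol adduct 12 is a transient mixture of diastereomers that is erased on aromatization. LiN(SiMe3)2, LiN(i-Pr)2 and n-C6H13MgBr are taken as purchased solutions.

**Route**

Step 1
Reactants: 1 hexanoyl chloride
Product: 2 N-methoxy-N-methylhexanamide
Conditions: MeNH(OMe)·HCl, K2CO3, CH2Cl2/H2O, 0 °C to rt
Reagents that add atoms: N,O-dimethylhydroxylamine hydrochloride, CNOC.Cl
Why: Schotten–Baumann N-acylation of the hydroxylamine by the acid chloride should be fast and clean, and it provides a Weinreb amide as an acyl donor that cannot over-react in step 3.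

Step 2
Reactants: 3 2,2,6-trimethyl-4H-1,3-dioxin-4-one; 4 acetyl chloride
Product: 6 2,2-dimethyl-6-(2-oxopropyl)-4H-1,3-dioxin-4-one, via lithium dienolate 5 (not isolated)
Conditions: 3 (2 equiv), LiN(SiMe3)2 (2 equiv), THF, −78 °C; then 4 (1 equiv), −78 °C; 1 M HCl
Reagents that add atoms: none
Why: Deprotonation of the C6 methyl gives the cross-conjugated dienolate 5, which is C-acylated at its exocyclic carbon by the acid chloride (acylation of a dioxinone dienolate, a vinylogous Claisen-type reaction), the second equivalent of 5 taking up the proton of the more acidic product so that the new ketone is protected as its enolate.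

Step 3
Reactants: 6 2,2-dimethyl-6-(2-oxopropyl)-4H-1,3-dioxin-4-one; 2 N-methoxy-N-methylhexanamide
Product: 8 6-(2,4-dioxononyl)-2,2-dimethyl-4H-1,3-dioxin-4-one, via dilithium dianion 7 (not isolated)
Conditions: LiN(i-Pr)2 (2.2 equiv), THF, −78 °C; then 2, −78 to −20 °C; 1 M HCl
Reagents that add atoms: none
Why: The dianion reacts at its last-formed, most basic terminal carbon, and acylation by the Weinreb amide stops at the chelated tetrahedral adduct, so the beta-diketone appears only on acidic work-up and neither double acylation nor proton quenching of 7 should interfere (Weinreb ketone synthesis used as a dianion Claisen acylation).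

Step 4
Reactants: 8 6-(2,4-dioxononyl)-2,2-dimethyl-4H-1,3-dioxin-4-one; 9 benzyl alcohol
Product: 13 benzyl 2,4-dihydroxy-6-pentylbenzoate, via acylketene 10 (not isolated), via triketo benzyl ester 11 (not isolated), via cyclic aldol adduct 12 (not isolated)
Conditions: 9 (1.5 equiv), PhMe, 110 °C; then Cs2CO3, CH2Cl2/i-PrOH, rt; then HCl (4 M in 1,4-dioxane), rt
Reagents that add atoms: none
Why: Heating drives a retro-[4+2] of the dioxinone that releases acetone and acylketene 10, and benzyl alcohol adds to the ketene carbon to give the open triketo ester 11, which creates the ester C–O bond. Cs2CO3 then forms the enolate at chain C2, whose addition to the C7 ketone is a 6-(enolendo)-exo-trig aldol that makes the bond later numbered C1–C6 of ring B and gives carbinol 12; HCl dehydrates 12 and the two remaining ring ketones enolize, so ring B is closed by carbon–carbon bond formation and not by lactonization. The closest known reaction type is the thermolysis of diketo-dioxinones in the presence of an alcohol followed by carbonate-mediated aldol cyclization and acid aromatization to beta-resorcylate esters, a biomimetic polyketide fold established on this substrate class. No stereocentre remains, since the carbinol carbon and the ester-bearing carbon of 12 both become aromatic. The step needs intermolecular ketene capture to outrun O-acylation by the C5 enol (which would give a 4-hydroxy-2-pyranone) and needs the C2-to-C7 pairing; the first is secured by excess benzyl alcohol present from the start, the second by the chain itself, because the more acidic C4 and C6 methylenes have no ketone at six-ring distance (only the slow C6-to-C1 Claisen onto the ester), C8 is singly activated and not enolized by carbonate, and the C2-to-C7 aldol alone is pulled forward irreversibly by aromatization. The product should emerge with the acid masked as its benzyl ester, the 2-hydroxyl hydrogen-bonded to the ester carbonyl and the 4-hydroxyl free.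

Step 5
Reactants: 14 1-(bromomethyl)-3,5-dimethoxybenzene; 15 n-hexylmagnesium bromide
Product: 16 1-heptyl-3,5-dimethoxybenzene
Conditions: Li2CuCl4 (3 mol %), THF, −10 °C to rt
Reagents that add atoms: none
Why: Copper-catalysed coupling of a benzylic bromide with a primary alkyl Grignard reagent (Kochi coupling) should join the two sp3 carbons cleanly, the aryl methyl ethers being inert.

Step 6
Reactants: 16 1-heptyl-3,5-dimethoxybenzene
Product: 18 2-heptyl-4,6-dimethoxybenzaldehyde, via aryl iminium chloride 17 (not isolated)
Conditions: POCl3, DMF, 0 to 70 °C; then H2O, 0 °C to rt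
Reagents that add atoms: N,N-dimethylformamide, CN(C)C=O; water, O
Why: Vilsmeier–Haack formylation should take place at the ring position next to the heptyl group, which is para to one methoxy and ortho to the other, in preference to the more crowded position between the two methoxy groups, and hydrolysis of iminium salt 17 gives the aldehyde.

Step 7
Reactants: 18 2-heptyl-4,6-dimethoxybenzaldehyde
Product: 19 2-heptyl-4,6-dimethoxybenzoic acid
Conditions: NaClO2, NaH2PO4, 2-methyl-2-butene, t-BuOH/H2O, rt
Reagents that add atoms: sodium chlorite, [Na+].[O-]Cl=O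
Why: Pinnick oxidation converts the hindered aryl aldehyde to the acid under buffered conditions, the alkene scavenger intercepting hypochlorous acid before it can chlorinate the electron-rich ring.

Step 8
Reactants: 19 2-heptyl-4,6-dimethoxybenzoic acid; 13 benzyl 2,4-dihydroxy-6-pentylbenzoate
Product: 21 benzyl 4-[(2-heptyl-4,6-dimethoxybenzoyl)oxy]-2-hydroxy-6-pentylbenzoate, via mixed trifluoroacetic anhydride 20 (not isolated)
Conditions: (CF3CO)2O, PhMe, rt; aq. NaHCO3 work-up
Reagents that add atoms: none
Why: Trifluoroacetic anhydride turns the hindered, electron-rich acid into mixed anhydride 20, an acylium-like aroyl donor that should acylate the unchelated, more nucleophilic 4-hydroxyl of 13 while the 2-hydroxyl stays locked in its hydrogen bond to the ester carbonyl (mixed-anhydride esterification of a phenol, the usual depside coupling).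

Step 9
Reactants: 21 benzyl 4-[(2-heptyl-4,6-dimethoxybenzoyl)oxy]-2-hydroxy-6-pentylbenzoate
Product: 22 benzyl 4-[(2-heptyl-4,6-dimethoxybenzoyl)oxy]-2-methoxy-6-pentylbenzoate
Conditions: MeI, K2CO3, DMF, rt to 40 °C
Reagents that add atoms: iodomethane, CI
Why: Williamson etherification in a dipolar aprotic solvent breaks the hydrogen bond and methylates the only remaining phenol, while the benzyl ester and the doubly ortho-substituted aryl benzoate should tolerate anhydrous carbonate.

Step 10
Reactants: 22 benzyl 4-[(2-heptyl-4,6-dimethoxybenzoyl)oxy]-2-methoxy-6-pentylbenzoate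
Product: 23 4-[(2-heptyl-4,6-dimethoxybenzoyl)oxy]-2-methoxy-6-pentylbenzoic acid
Conditions: H2 (1 atm), Pd/C, EtOAc, rt
Reagents that add atoms: none
Why: Catalytic hydrogenolysis cleaves the benzylic C–O bond of the ester only, since the molecule holds no alkene and the aryl ester and methyl ethers are inert to these conditions.

**Compound list**

1 | hexanoyl chloride | CCCCCC(=O)Cl | starting material
2 | N-methoxy-N-methylhexanamide | CCCCCC(=O)N(C)OC | intermediate
3 | 2,2,6-trimethyl-4H-1,3-dioxin-4-one | CC1=CC(=O)OC(C)(C)O1 | starting material
4 | acetyl chloride | CC(=O)Cl | starting material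
5 | lithium 2,2-dimethyl-6-methylidene-6H-1,3-dioxin-4-olate (dienolate of 3) | C=C1C=C(O[Li])OC(C)(C)O1 | intermediate (not isolated)
6 | 2,2-dimethyl-6-(2-oxopropyl)-4H-1,3-dioxin-4-one | CC(=O)CC1=CC(=O)OC(C)(C)O1 | intermediate
7 | dilithium dianion of 6 (deprotonated at the ring-adjacent CH2 and at the terminal CH3, drawn as the dienediolate) | C=C(O[Li])C=C1C=C(O[Li])OC(C)(C)O1 | intermediate (not isolated)
8 | 6-(2,4-dioxononyl)-2,2-dimethyl-4H-1,3-dioxin-4-one | CCCCCC(=O)CC(=O)CC1=CC(=O)OC(C)(C)O1 | intermediate
9 | benzyl alcohol | OCc1ccccc1 | starting material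
10 | 3,5,7-trioxododec-1-en-1-one (acylketene) | CCCCCC(=O)CC(=O)CC(=O)C=C=O | intermediate (not isolated)
11 | benzyl 3,5,7-trioxododecanoate | CCCCCC(=O)CC(=O)CC(=O)CC(=O)OCc1ccccc1 | intermediate (not isolated)
12 | benzyl 2-hydroxy-4,6-dioxo-2-pentylcyclohexane-1-carboxylate (mixture of diastereomers) | CCCCCC1(O)CC(=O)CC(=O)C1C(=O)OCc1ccccc1 | intermediate (not isolated)
13 | benzyl 2,4-dihydroxy-6-pentylbenzoate | CCCCCc1cc(O)cc(O)c1C(=O)OCc1ccccc1 | intermediate
14 | 1-(bromomethyl)-3,5-dimethoxybenzene | COc1cc(CBr)cc(OC)c1 | starting material
15 | n-hexylmagnesium bromide | CCCCCC[Mg]Br | starting material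
16 | 1-heptyl-3,5-dimethoxybenzene | CCCCCCCc1cc(OC)cc(OC)c1 | intermediate
17 | [(2-heptyl-4,6-dimethoxyphenyl)methylidene]dimethyliminium chloride | CCCCCCCc1cc(OC)cc(OC)c1C=[N+](C)C.[Cl-] | intermediate (not isolated)
18 | 2-heptyl-4,6-dimethoxybenzaldehyde | CCCCCCCc1cc(OC)cc(OC)c1C=O | intermediate
19 | 2-heptyl-4,6-dimethoxybenzoic acid | CCCCCCCc1cc(OC)cc(OC)c1C(=O)O | intermediate
20 | 2-heptyl-4,6-dimethoxybenzoic trifluoroacetic anhydride | CCCCCCCc1cc(OC)cc(OC)c1C(=O)OC(=O)C(F)(F)F | intermediate (not isolated)
21 | benzyl 4-[(2-heptyl-4,6-dimethoxybenzoyl)oxy]-2-hydroxy-6-pentylbenzoate | CCCCCCCc1cc(OC)cc(OC)c1C(=O)Oc1cc(CCCCC)c(C(=O)OCc2ccccc2)c(O)c1 | intermediate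
22 | benzyl 4-[(2-heptyl-4,6-dimethoxybenzoyl)oxy]-2-methoxy-6-pentylbenzoate | CCCCCCCc1cc(OC)cc(OC)c1C(=O)Oc1cc(CCCCC)c(C(=O)OCc2ccccc2)c(OC)c1 | intermediate
23 | 4-[(2-heptyl-4,6-dimethoxybenzoyl)oxy]-2-methoxy-6-pentylbenzoic acid | CCCCCCCc1cc(OC)cc(OC)c1C(=O)Oc1cc(CCCCC)c(C(=O)O)c(OC)c1 | target

**Step count**

Total steps: 10.
Longest linear sequence: 6 steps (steps 2, 3, 4, 8, 9, 10; the ring A line through steps 5, 6, 7, 8, 9, 10 is equally long).

**Steps most likely to fail**

1. Step 4. The ketene may be captured within the molecule by the enolized C5 oxygen (lactonization to a pyranone) faster than by benzyl alcohol, the open chain may cyclize in the wrong sense, or the ester may exchange during the base and acid phases. The fallback sets out from 8 and comes back at 13, and it closes the ring before the ester is made. Stirring 8 with Et3N in CH2Cl2 at rt, without heating and without alcohol, should let C5 of the intact dioxinone add to the terminal side-chain ketone and, after loss of water, give 7-hydroxy-2,2-dimethyl-5-pentyl-4H-1,3-benzodioxin-4-one F1. Sodium benzyloxide (benzyl alcohol, NaH, THF, 0 to 50 °C) should then open the benzodioxinone at its carbonyl with loss of acetone to give 13.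

2. Step 3. Dianion formation may be incomplete, acylation may occur on oxygen or stall through proton transfer, and the sensitive diketone may self-condense during work-up and chromatography. The fallback sets out from 6 and comes back at 8, replacing the acylation by an aldol addition and an oxidation. Dianion 7 (LiN(i-Pr)2, THF, −78 °C) is added to hexanal to give racemic 6-(4-hydroxy-2-oxononyl)-2,2-dimethyl-4H-1,3-dioxin-4-one F2; the alkoxide formed cannot quench or re-acylate the dianion. Dess–Martin periodinane in CH2Cl2 then oxidizes the secondary alcohol to the beta-diketone 8.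

3. Step 9. Alkylation of the hydrogen-bonded, doubly flanked phenoxide may be slow enough for carbonate to cleave or transfer the depside acyl group. The fallback sets out from 13 and comes back at 22, installing the methyl ether before the depside bond exists; it also removes the regiochemical demand of step 8.
   - Allyl bromide (1.05 equiv) and K2CO3 in acetone at rt should alkylate only the free 4-hydroxyl to give benzyl 2-hydroxy-6-pentyl-4-(prop-2-en-1-yloxy)benzoate F3.
   - MeI and K2CO3 in DMF then give benzyl 2-methoxy-6-pentyl-4-(prop-2-en-1-yloxy)benzoate F4.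
   - Pd(PPh3)4 with morpholine in THF removes the allyl group to give benzyl 4-hydroxy-2-methoxy-6-pentylbenzoate F5.
   - Esterification of F5 with 19 under (CF3CO)2O in toluene, through mixed anhydride 20, should give 22.

**Further compounds**

F1 | step 4 | 7-hydroxy-2,2-dimethyl-5-pentyl-4H-1,3-benzodioxin-4-one | CCCCCc1cc(O)cc2OC(C)(C)OC(=O)c12
F2 | step 3 | 6-(4-hydroxy-2-oxononyl)-2,2-dimethyl-4H-1,3-dioxin-4-one (racemic) | CCCCCC(O)CC(=O)CC1=CC(=O)OC(C)(C)O1
F3 | step 9 | benzyl 2-hydroxy-6-pentyl-4-(prop-2-en-1-yloxy)benzoate | CCCCCc1cc(OCC=C)cc(O)c1C(=O)OCc1ccccc1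
F4 | step 9 | benzyl 2-methoxy-6-pentyl-4-(prop-2-en-1-yloxy)benzoate | CCCCCc1cc(OCC=C)cc(OC)c1C(=O)OCc1ccccc1
F5 | step 9 | benzyl 4-hydroxy-2-methoxy-6-pentylbenzoate | CCCCCc1cc(O)cc(OC)c1C(=O)OCc1ccccc1
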